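## Retrosynthetic overview

1. The epoxy spiro-lactone (C12, C13, C15, C16) comes from an enol lactone, itself from the C12 acid and C16 aldehyde that both hang on C13 (masked as CO2tBu and CH2CH(OMe)2). The epoxide oxygen is brought from C16 onto C15 with inversion (bromo lactol), because the 14β-CO2Me group covers that face against outside oxidants.
2. Ring B is closed last. The C7 oxygen and the carbonyl of the C14 ester (C17) are 1,4-related through C8, so C7–C8 is made by an intramolecular Stetter addition of a C7 aldehyde to the ring C cyclopentene ester (C8=C14). C8 and C14 are both enolisable and settle thermodynamically.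
3. Rings A and C are joined at C9–C10 by Tsuji–Trost allylation of 2-methylcyclohexane-1,3-dione. A CBS desymmetrisation sets C1 and C10, followed by stepwise C4 gem-dimethylation, allyl addition at C5, 1,5-acetonide formation and ozonolysis.
4. Ring C comes from tert-butyl 2-oxocyclopentanecarboxylate: C13 by asymmetric phase-transfer allylation, the C14 ester by triflate carbonylation, C9–O by allylic oxidation and CBS reduction.
5. Ring order: ring C (purchased) → ring A (purchased, joined at C9–C10) → ring B (Stetter) → spiro-lactone → epoxide.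

Key step: step 16

Remark: cassane numbering is used (C17 = carbon of the C14 ester, C18/C19 = methyls on C4, C20 = methyl on C10); β is the face of the C10 methyl group.
Remark: the phase-transfer catalyst antipode in step 1 is taken to be the one that gives the (R)-ester 3.
Remark: in enol lactone 30 the 14β-CO2Me group is cis to C15 and shields the C14 side of C15=C16, which is the side that carries the epoxide oxygen in the target; a direct dioxirane epoxidation is therefore expected on the wrong face, and steps 22–23 replace it.

## Route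

Step 1
Reactants: 1 tert-butyl 2-oxocyclopentane-1-carboxylate; 2 allyl bromide
Product: 3 tert-butyl (R)-2-oxo-1-(prop-2-enyl)cyclopentane-1-carboxylate
Conditions: chiral C2-symmetric N-spiro bis(binaphthyl)ammonium bromide (1 mol %), K2CO3 (sat. aq.), toluene, 0 °C
Reagents that add atoms: none
Why: Asymmetric phase-transfer alkylation of a β-keto ester: the chiral ammonium cation pairs with the enolate and shields one face, so allylation sets the quaternary C13 centre as (R).

Step 2
Reactants: 3 tert-butyl (R)-2-oxo-1-(prop-2-enyl)cyclopentane-1-carboxylate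
Product: 5 tert-butyl (R)-1-(2,2-dimethoxyethyl)-2-oxocyclopentane-1-carboxylate, via keto aldehyde 4 (not isolated)
Conditions: O3, CH2Cl2/MeOH, −78 °C; Me2S; then HC(OMe)3, PPTS, MeOH, rt
Reagents that add atoms: ozone, O=[O+][O-] (aldehyde oxygen of 4, lost again on acetal formation); trimethyl orthoformate, COC(OC)OC (both methoxy groups of 5)
Why: Ozonolysis of the only alkene with reductive work-up, then acid-catalysed acetalisation of the aldehyde, which is much faster than ketalisation of the hindered ring ketone; C13 is untouched.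

Step 3
Reactants: 5 tert-butyl (R)-1-(2,2-dimethoxyethyl)-2-oxocyclopentane-1-carboxylate
Product: 6 tert-butyl (R)-1-(2,2-dimethoxyethyl)-2-(trifluoromethylsulfonyloxy)cyclopent-2-ene-1-carboxylate
Conditions: KN(SiMe3)2, THF, −78 °C; PhNTf2, −78 to 0 °C
Reagents that add atoms: N-phenylbis(trifluoromethanesulfonimide), O=S(=O)(N(c1ccccc1)S(=O)(=O)C(F)(F)F)C(F)(F)F
Why: Enol triflate formation: C13 is quaternary, so the ketone enolises only towards C8 and the triflimide traps the enolate on oxygen.

Step 4
Reactants: 6 enol triflate
Product: 7 1-tert-butyl 2-methyl (R)-1-(2,2-dimethoxyethyl)cyclopent-2-ene-1,2-dicarboxylate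
Conditions: Pd(OAc)2, dppp, CO (1 atm), Et3N, MeOH/DMF, 60 °C
Reagents that add atoms: carbon monoxide, [C-]#[O+]; methanol, CO
Why: Palladium-catalysed methoxycarbonylation of an enol triflate (oxidative addition, CO insertion, methanolysis) installs the C14 ester carbon C17 and fixes the C8=C14 double bond.

Step 5
Reactants: 7 cyclopentene diester
Product: 8 1-tert-butyl 2-methyl (S)-1-(2,2-dimethoxyethyl)-4-oxocyclopent-2-ene-1,2-dicarboxylate
Conditions: Rh2(cap)4 (dirhodium tetracaprolactamate, 1 mol %), tBuOOH (70 % aq.), K2CO3, CH2Cl2, rt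
Reagents that add atoms: tert-butyl hydroperoxide, CC(C)(C)OO
Why: Allylic C–H oxidation of a cycloalkene carboxylate: C9 is the only allylic CH2 because C13 is quaternary, so the 4-oxo enoate is the only product expected (the descriptor changes only through priorities).

Step 6
Reactants: 8 4-oxo enoate
Product: 9 1-tert-butyl 2-methyl (1R,4S)-1-(2,2-dimethoxyethyl)-4-hydroxycyclopent-2-ene-1,2-dicarboxylate (hydroxyl cis to the dimethoxyethyl arm)
Conditions: (R)-2-methyl-CBS-oxazaborolidine (10 mol %), catecholborane, toluene, −78 °C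
Reagents that add atoms: none
Why: CBS reduction under reagent control: the catalyst reads alkenyl C8 as the large and C11H2 as the small group, so the (R)-oxazaborolidine should give the (4S)-alcohol with the C9 hydroxyl cis to the C15 arm, and any C9 epimer is removed by chromatography.

Step 7
Reactants: 9 allylic alcohol
Product: 10 1-tert-butyl 2-methyl (1R,4S)-1-(2,2-dimethoxyethyl)-4-(methoxycarbonyloxy)cyclopent-2-ene-1,2-dicarboxylate
Conditions: ClCO2Me, pyridine, DMAP (cat.), CH2Cl2, 0 °C
Reagents that add atoms: methyl chloroformate, COC(=O)Cl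
Why: O-Acylation of the allylic alcohol gives the carbonate leaving group with C9 unchanged.

Step 8
Reactants: 10 allylic carbonate; 11 2-methylcyclohexane-1,3-dione
Product: 12 1-tert-butyl 2-methyl (1R,4S)-1-(2,2-dimethoxyethyl)-4-(1-methyl-2,6-dioxocyclohexyl)cyclopent-2-ene-1,2-dicarboxylate
Conditions: Pd2(dba)3·CHCl3 (2.5 mol %), PPh3 (10 mol %), THF, 40 °C
Reagents that add atoms: none
Why: Tsuji–Trost allylation: zerovalent palladium ionises the carbonate with inversion, the methoxide set free deprotonates the dione, and the soft enolate attacks C9 anti to palladium and distal to the ester, so C9–C10 forms with net retention (C10 cis to the C15 arm, 9α-H) and the C8=C14 enoate stays conjugated.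

Step 9
Reactants: 12 coupled dione
Product: 13 hydroxy ketone: ring A with 1α-hydroxyl (1S), 5-oxo and 10β-methyl, joined through C10 to C9 of the ring C diester
Conditions: (R)-2-methyl-CBS-oxazaborolidine (20 mol %), catecholborane, toluene/THF, −40 °C
Reagents that add atoms: none
Why: CBS desymmetrisation of a 2,2-disubstituted 1,3-dione: the (R)-catalyst fixes the new carbinol as (S) (quaternary C10 as large group) and hydride can only enter from the methyl face, anti to the bulky cyclopentenyl group, so only one of the two diastereotopic carbonyls is reduced and C1 (α-OH) and C10 (β-methyl) are set together.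

Step 10
Reactants: 13 hydroxy ketone
Product: 14 1α-triethylsilyl ether of 13
Conditions: TESCl, imidazole, DMF, rt
Reagents that add atoms: chlorotriethylsilane, CC[Si](Cl)(CC)CC
Why: Silylation of the secondary C1 alcohol prevents retro-aldol cleavage and O-methylation in the following base steps.

Step 11
Reactants: 14 silyl ether ketone; 15 methyl iodide
Product: 16 4-monomethyl-5-ketone (C4 epimers, 1α-OTES)
Conditions: LiN(iPr)2 (1.1 equiv), THF, −78 °C; then 15 (1.2 equiv), −78 to −20 °C
Reagents that add atoms: none
Why: Kinetic enolate alkylation: the C5 ketone can enolise only towards C4 because C10 is quaternary, deprotonation there is faster than removal of the hindered γ-hydrogen at C9 of the enoate, and the 5-(enolendo)-exo-trig Michael closure onto C8 is geometrically disfavoured, so methyl iodide C-methylates the lithium enolate; the C4 centre forms as an epimer mixture that does not matter because it becomes the gem-dimethyl carbon in the next step.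

Step 12
Reactants: 16 4-monomethyl-5-ketone; 15 methyl iodide
Product: 17 4,4-dimethyl-5-ketone (1α-OTES)
Conditions: LiN(iPr)2 (1.2 equiv), THF, −78 to 0 °C; recool, then 15 (2 equiv), DMPU, −78 to 0 °C
Reagents that add atoms: none
Why: Second enolate alkylation of the α-methyl ketone: the tetrasubstituted C4=C5 enolate is the only one that can form, DMPU raises its reactivity, and C-methylation with methyl iodide gives the C4 gem-dimethyl group and removes the C4 stereocentre.

Step 13
Reactants: 17 4,4-dimethyl-5-ketone; 18 allylmagnesium bromide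
Product: 19 5β-allyl-5α-hydroxy compound (1α-OTES)
Conditions: ZnCl2 (transmetallation to allylzinc), THF, −78 to 0 °C; aq. NH4Cl
Reagents that add atoms: none
Why: Allylzinc addition to a ketone through a six-membered allyl-transposition transition state, with both esters inert to the zinc reagent: the α-face of C5 is blocked by the axial 1α-silyloxy group and by the C9 substituent on C10, so the allyl group should enter from the β-face and leave the tertiary hydroxyl 5α.

Step 14
Reactants: 19 allyl carbinol
Product: 21 5β-allyl 1α,5α-O-isopropylidene acetal, via diol 20 (not isolated)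
Conditions: CSA (cat.), MeOH, rt; concentrate; Me2C(OMe)2, acetone, CSA (cat.), rt
Reagents that add atoms: 2,2-dimethoxypropane, COC(C)(C)OC
Why: Acid-catalysed methanolysis of the TES ether followed by acetonide formation across the syn-diaxial 1α,5α-diol (a check on C5, since a 5β-alcohol could not be bridged); the dimethyl acetal only exchanges with itself in methanol and the tert-butyl ester is stable to CSA.

Step 15
Reactants: 21 allyl acetonide
Product: 22 C7 aldehyde: 5β-(2-oxoethyl) 1α,5α-acetonide linked at C9–C10 to the ring C cyclopentene ester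
Conditions: O3, CH2Cl2, −78 °C (Sudan red 7B end point); PPh3, −78 °C to rt
Reagents that add atoms: ozone, O=[O+][O-]
Why: Ozonolysis with a dye end point cleaves the electron-rich terminal alkene much faster than the electron-poor trisubstituted C8=C14 enoate, and PPh3 reduces the ozonide to the C7 aldehyde.

Step 16
Reactants: 22 C7 aldehyde
Product: 24 tricyclic 7-ketone (8β-H; 9α-H; 14β-CO2Me; 1α,5α-acetonide), via kinetic C8/C14 epimer mixture 23 (not isolated)
Conditions: 2-(pentafluorophenyl)-6,7-dihydro-5H-pyrrolo[2,1-c][1,2,4]triazol-2-ium tetrafluoroborate (20 mol %), KN(SiMe3)2 (18 mol %), toluene, rt to 60 °C; then DBU (0.5 equiv), 60 °C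
Reagents that add atoms: none
Why: The carbene from the triazolium salt adds to the C7 aldehyde and tautomerises to the Breslow intermediate, an acyl-anion equivalent, which adds in conjugate fashion to C8 of the cyclopentene ester; protonation of the ester enolate at C14 and loss of the carbene give the 7-ketone (intramolecular Stetter reaction, closest precedent the cyclisation of aliphatic aldehydes onto β-substituted and α,β-disubstituted acrylates). Ring B closes in the 6-exo-trig mode, with C8=C14 exocyclic to the new ring. C8, α to the new ketone, is set under thermodynamic control: DBU should equilibrate it to the trans B/C fusion (8β-H), because the cis isomer would hold C14 axial and syn to the C10 methyl group. C14 is equilibrated likewise to the 14β-ester, trans to C7 and trans to the CO2tBu group on C13, while C5, C9, C10 and C13 cannot enolise. The step needs acyl-anion addition to win over aldol, benzoin and elimination pathways: the aldehyde is neopentyl-like and self-condenses poorly, the acetonide ties up the C5 oxygen so that retro-aldol loss of the aldehyde cannot occur, and the tether allows only the six-membered closure.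

Step 17
Reactants: 24 tricyclic 7-ketone
Product: 25 1α,5α-dihydroxy-7-ketone
Conditions: CSA (cat.), MeOH, rt
Reagents that add atoms: none
Why: Acid-catalysed transketalisation in methanol removes the acetonide as 2,2-dimethoxypropane while the dimethyl acetal is degenerate under these conditions, freeing the 5α-hydroxyl that directs the next step.

Step 18
Reactants: 25 dihydroxy ketone
Product: 26 1α,5α,7β-triol
Conditions: Me4NBH(OAc)3, MeCN/AcOH, −30 °C
Reagents that add atoms: none
Why: Hydroxyl-directed reduction of a β-hydroxy ketone with triacetoxyborohydride (Evans–Saksena type): the axial 5α-hydroxyl binds boron and delivers hydride intramolecularly to the α-face of C7, which should give the anti 1,3-diol, that is the equatorial 7β-alcohol.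

Step 19
Reactants: 26 triol
Product: 27 1α,7β-diacetate with free 5α-hydroxyl
Conditions: Ac2O, DMAP, pyridine, rt to 40 °C
Reagents that add atoms: acetic anhydride, CC(=O)OC(C)=O
Why: DMAP-catalysed acetylation esterifies the two secondary hydroxyls at C1 and C7, while the tertiary 5-hydroxyl between two quaternary carbons is not acylated under these conditions.

Step 20
Reactants: 27 diacetate
Product: 29 spiro lactol (5-hydroxy-γ-lactone on C13; C16 epimers), via aldehydo acid 28 (not isolated)
Conditions: TFA/CH2Cl2/H2O (10:10:1), 0 °C to rt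
Reagents that add atoms: water, O
Why: Acidolysis of the tert-butyl ester and hydrolysis of the dimethyl acetal give the γ-aldehydo acid, which closes at once to the five-membered acyl lactol, helped by the quaternary C13; the C16 configuration is of no consequence.

Step 21
Reactants: 29 spiro lactol
Product: 30 spiro enol lactone (C15=C16)
Conditions: Ac2O, NaOAc, 100 °C
Reagents that add atoms: none
Why: Classical enol lactonisation of a γ-oxo acid (mixed anhydride or pseudo-acid acetate, then loss of acetic acid); C13 carries no hydrogen, so only the C15=C16 enol lactone can form.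

Step 22
Reactants: 30 spiro enol lactone
Product: 31 15-bromo lactol (bromine on the C11 side of the lactone; C16 epimers)
Conditions: NBS, THF/H2O, 0 °C
Reagents that add atoms: N-bromosuccinimide, O=C1CCC(=O)N1Br; water, O
Why: Bromohydroxylation of an enol ester: Br+ adds to the nucleophilic C15 from the open face syn to C11 (anti to the 14β-ester that is cis to C15) and water captures the acyloxycarbenium ion at C16, which sets C15 with bromine on the C11 side.

Step 23
Reactants: 31 bromo lactol
Product: 32 spirocaesalmin
Conditions: Ag2O, 4 Å molecular sieves, CH2Cl2, rt, dark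
Reagents that add atoms: none
Why: Proposed new method: silver-assisted loss of bromide from C15 with backside attack of the C16 lactol oxygen (intramolecular SN2, inversion at C15) should close the oxirane on the C14 face, the face an external oxidant cannot reach, and C16 follows because the epoxide can only be cis-fused; the closest known reaction types are the Ag2O closure of trans-halohydrins to epoxides and the closure of 2-halo or 2-sulfonyloxy hemiacetals to 1,2-anhydro sugars, here extended to an acyl lactol.

## Compound list

1 | tert-butyl 2-oxocyclopentane-1-carboxylate | CC(C)(C)OC(=O)C1CCCC1=O | starting material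
2 | allyl bromide | C=CCBr | starting material
3 | tert-butyl (R)-2-oxo-1-(prop-2-enyl)cyclopentane-1-carboxylate | O=C1CCC[C@]1(CC=C)C(=O)OC(C)(C)C | intermediate
4 | tert-butyl (R)-2-oxo-1-(2-oxoethyl)cyclopentane-1-carboxylate | O=C1CCC[C@]1(CC=O)C(=O)OC(C)(C)C | intermediate (not isolated)
5 | tert-butyl (R)-1-(2,2-dimethoxyethyl)-2-oxocyclopentane-1-carboxylate | O=C1CCC[C@]1(CC(OC)OC)C(=O)OC(C)(C)C | intermediate
6 | tert-butyl (R)-1-(2,2-dimethoxyethyl)-2-(trifluoromethylsulfonyloxy)cyclopent-2-ene-1-carboxylate | FC(F)(F)S(=O)(=O)OC1=CCC[C@]1(CC(OC)OC)C(=O)OC(C)(C)C | intermediate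
7 | 1-tert-butyl 2-methyl (R)-1-(2,2-dimethoxyethyl)cyclopent-2-ene-1,2-dicarboxylate | COC(=O)C1=CCC[C@]1(CC(OC)OC)C(=O)OC(C)(C)C | intermediate
8 | 1-tert-butyl 2-methyl (S)-1-(2,2-dimethoxyethyl)-4-oxocyclopent-2-ene-1,2-dicarboxylate | COC(=O)C1=CC(=O)C[C@]1(CC(OC)OC)C(=O)OC(C)(C)C | intermediate
9 | 1-tert-butyl 2-methyl (1R,4S)-1-(2,2-dimethoxyethyl)-4-hydroxycyclopent-2-ene-1,2-dicarboxylate | O[C@H]1C[C@](CC(OC)OC)(C(=O)OC(C)(C)C)C(C(=O)OC)=C1 | intermediate
10 | 1-tert-butyl 2-methyl (1R,4S)-1-(2,2-dimethoxyethyl)-4-(methoxycarbonyloxy)cyclopent-2-ene-1,2-dicarboxylate | COC(=O)O[C@H]1C[C@](CC(OC)OC)(C(=O)OC(C)(C)C)C(C(=O)OC)=C1 | intermediate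
11 | 2-methylcyclohexane-1,3-dione | CC1C(=O)CCCC1=O | starting material
12 | 1-tert-butyl 2-methyl (1R,4S)-1-(2,2-dimethoxyethyl)-4-(1-methyl-2,6-dioxocyclohexyl)cyclopent-2-ene-1,2-dicarboxylate | CC1(C(=O)CCCC1=O)[C@H]1C[C@](CC(OC)OC)(C(=O)OC(C)(C)C)C(C(=O)OC)=C1 | intermediate
13 | hydroxy ketone (ring A: 1α-OH, 5-oxo, 10β-methyl; C10–C9 bond to ring C diester) | O=C1CCC[C@H](O)[C@]1(C)[C@H]1C[C@](CC(OC)OC)(C(=O)OC(C)(C)C)C(C(=O)OC)=C1 | intermediate
14 | 1α-triethylsilyl ether of 13 | O=C1CCC[C@H](O[Si](CC)(CC)CC)[C@]1(C)[C@H]1C[C@](CC(OC)OC)(C(=O)OC(C)(C)C)C(C(=O)OC)=C1 | intermediate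
15 | methyl iodide | CI | starting material
16 | 4-monomethyl-5-ketone (C4 epimers, 1α-OTES) | O=C1C(C)CC[C@H](O[Si](CC)(CC)CC)[C@]1(C)[C@H]1C[C@](CC(OC)OC)(C(=O)OC(C)(C)C)C(C(=O)OC)=C1 | intermediate
17 | 4,4-dimethyl-5-ketone (1α-OTES) | O=C1C(C)(C)CC[C@H](O[Si](CC)(CC)CC)[C@]1(C)[C@H]1C[C@](CC(OC)OC)(C(=O)OC(C)(C)C)C(C(=O)OC)=C1 | intermediate
18 | allylmagnesium bromide | C=CC[Mg]Br | starting material
19 | 5β-allyl-5α-hydroxy compound (1α-OTES) | C=CC[C@@]1(O)C(C)(C)CC[C@H](O[Si](CC)(CC)CC)[C@]1(C)[C@H]1C[C@](CC(OC)OC)(C(=O)OC(C)(C)C)C(C(=O)OC)=C1 | intermediate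
20 | 5β-allyl-1α,5α-diol | C=CC[C@@]1(O)C(C)(C)CC[C@H](O)[C@]1(C)[C@H]1C[C@](CC(OC)OC)(C(=O)OC(C)(C)C)C(C(=O)OC)=C1 | intermediate (not isolated)
21 | 5β-allyl 1α,5α-O-isopropylidene acetal | C=CC[C@@]1(OC(C)(C)O2)C(C)(C)CC[C@H]2[C@]1(C)[C@H]1C[C@](CC(OC)OC)(C(=O)OC(C)(C)C)C(C(=O)OC)=C1 | intermediate
22 | C7 aldehyde, Stetter precursor (1α,5α-acetonide) | O=CC[C@@]1(OC(C)(C)O2)C(C)(C)CC[C@H]2[C@]1(C)[C@H]1C[C@](CC(OC)OC)(C(=O)OC(C)(C)C)C(C(=O)OC)=C1 | intermediate
23 | tricyclic 7-ketones, epimeric at C8 and C14 | COC(=O)C1C2C(=O)C[C@@]3(OC(C)(C)O4)C(C)(C)CC[C@H]4[C@]3(C)[C@H]2C[C@]1(CC(OC)OC)C(=O)OC(C)(C)C | intermediate (not isolated)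
24 | tricyclic 7-ketone (8β-H, 9α-H, 14β-CO2Me, 1α,5α-acetonide) | COC(=O)[C@H]1[C@@H]2C(=O)C[C@@]3(OC(C)(C)O4)C(C)(C)CC[C@H]4[C@]3(C)[C@H]2C[C@]1(CC(OC)OC)C(=O)OC(C)(C)C | intermediate
25 | 1α,5α-dihydroxy-7-ketone | COC(=O)[C@H]1[C@@H]2C(=O)C[C@@]3(O)C(C)(C)CC[C@H](O)[C@]3(C)[C@H]2C[C@]1(CC(OC)OC)C(=O)OC(C)(C)C | intermediate
26 | 1α,5α,7β-triol | COC(=O)[C@H]1[C@@H]2[C@@H](O)C[C@@]3(O)C(C)(C)CC[C@H](O)[C@]3(C)[C@H]2C[C@]1(CC(OC)OC)C(=O)OC(C)(C)C | intermediate
27 | 1α,7β-diacetate, 5α-OH | COC(=O)[C@H]1[C@@H]2[C@@H](OC(C)=O)C[C@@]3(O)C(C)(C)CC[C@H](OC(C)=O)[C@]3(C)[C@H]2C[C@]1(CC(OC)OC)C(=O)OC(C)(C)C | intermediate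
28 | C12 acid / C16 aldehyde | COC(=O)[C@H]1[C@@H]2[C@@H](OC(C)=O)C[C@@]3(O)C(C)(C)CC[C@H](OC(C)=O)[C@]3(C)[C@H]2C[C@]1(CC=O)C(=O)O | intermediate (not isolated)
29 | spiro lactol (C16 epimers) | COC(=O)[C@H]1[C@@H]2[C@@H](OC(C)=O)C[C@@]3(O)C(C)(C)CC[C@H](OC(C)=O)[C@]3(C)[C@H]2C[C@]12C(=O)OC(O)C2 | intermediate
30 | spiro enol lactone | COC(=O)[C@H]1[C@@H]2[C@@H](OC(C)=O)C[C@@]3(O)C(C)(C)CC[C@H](OC(C)=O)[C@]3(C)[C@H]2C[C@]12C(=O)OC=C2 | intermediate
31 | 15-bromo lactol (Br on the C11 side, C16 epimers) | COC(=O)[C@H]1[C@@H]2[C@@H](OC(C)=O)C[C@@]3(O)C(C)(C)CC[C@H](OC(C)=O)[C@]3(C)[C@H]2C[C@]12C(=O)OC(O)[C@H]2Br | intermediate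
32 | spirocaesalmin | COC(=O)[C@H]1[C@@H]2[C@@H](OC(C)=O)C[C@@]3(O)C(C)(C)CC[C@H](OC(C)=O)[C@]3(C)[C@H]2C[C@]12C(=O)O[C@@H]1O[C@@H]12 | target

## Step count and risks

Total step count: 23. Longest linear sequence: 23 steps (from 1).

Steps most likely to fail:

1. Step 23 (labelled step). What may go wrong: the bromo lactol may open to the α-bromo aldehyde carboxylate, which can lose the C15 configuration by enolisation or close through the carboxylate onto C15 to a four-membered lactone; silver may also promote rearrangement of the acyloxy epoxide. The fallback uses known chemistry, sets out from enol lactone 30 and comes back at target 32 in one operation: a chiral-ketone-catalysed dioxirane epoxidation of the enol ester (Shi-type carbohydrate-derived ketone, KHSO5 as the triple salt 2KHSO5·KHSO4·K2SO4, buffered MeCN/dimethoxymethane–water, 0 °C). The ketone antipode is chosen so that reagent control sends oxygen to the C14 face, and the C15/C16 epimer would be separated. No new compound is made (F0).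

2. Step 16 (key step). What may go wrong: addition of the acyl-anion equivalent to the hindered trisubstituted acceptor may be too slow, so that aldehyde enolisation with Michael closure through C6, self-condensation, or β-elimination of the C5 oxygen take over. The fallback sets out from aldehyde 22. SmI2 (THF, tBuOH, −78 °C) should form the C7 ketyl radical, which cyclises 6-exo-trig onto C8 of the enoate; reduction of the α-ester radical and protonation give the 7-hydroxy tricycle F1 (epimers at C7, C8 and C14). Oxidation with DMP gives the ketone mixture 23, and DBU equilibration comes back to the route at 24.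

3. Step 13. What may go wrong: the doubly neopentyl ketone may not add the allyl reagent (or the adduct may revert), the esters may be attacked, or the facial selectivity may erode. The fallback sets out from ketone 17 and uses a smaller nucleophile. Ethynylmagnesium bromide with CeCl3 (THF, −78 °C) should add from the same β-face to give the 5-ethynyl carbinol F2. CSA/MeOH and then 2,2-dimethoxypropane give the ethynyl acetonide F3. Anti-Markovnikov hydration of the terminal alkyne by hydroboration with dicyclohexylborane and oxidation with NaBO3 comes back to the route at aldehyde 22, so step 15 is not needed.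

## Further compounds

F0 | step 23 | none | none
F1 | step 16 | 7-hydroxy tricycle (epimers at C7, C8, C14; 1α,5α-acetonide) | COC(=O)C1C2C(O)C[C@@]3(OC(C)(C)O4)C(C)(C)CC[C@H]4[C@]3(C)[C@H]2C[C@]1(CC(OC)OC)C(=O)OC(C)(C)C
F2 | step 13 | 5β-ethynyl-5α-hydroxy compound (1α-OTES) | C#C[C@@]1(O)C(C)(C)CC[C@H](O[Si](CC)(CC)CC)[C@]1(C)[C@H]1C[C@](CC(OC)OC)(C(=O)OC(C)(C)C)C(C(=O)OC)=C1
F3 | step 13 | 5β-ethynyl 1α,5α-O-isopropylidene acetal | C#C[C@@]1(OC(C)(C)O2)C(C)(C)CC[C@H]2[C@]1(C)[C@H]1C[C@](CC(OC)OC)(C(=O)OC(C)(C)C)C(C(=O)OC)=C1
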